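**Plan**
- The retrosynthesis first cuts the depside ester bond between the ring A carbonyl carbon and O-4 of ring B. Both halves are protected forms of one acid, 4-hydroxy-2-methoxy-6-pentylbenzoic acid.
- Each benzene ring carries the carboxyl carbon on C1, oxygen on C2 and C4 and the pentyl chain on C6. This is the alternating pattern of a hexanoyl-primed tetraketide, so the ring bond C1–C6 is cut back to an open-chain 3,5,7-triketo ester.
- The triketo ester is cut at C6–C7 into methyl 3,5-dioxohexanoate (from dehydroacetic acid) and methyl hexanoate.
- Forward: the chain is assembled (steps 1–2) and the one ring is closed (step 3). It is then differentiated by 4-O-benzylation, 2-O-methylation and saponification to the ring A acid, part of which is converted to the ring B phenol benzyl ester. The halves are joined by esterification and both benzyl groups are removed by hydrogenolysis.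
- The target has no stereocentre, so no stereocontrol is needed.

Key step: step 3

Assumption: Mg(OMe)2 (solution in methanol) and LiN(iPr)2 (solution in THF/hexanes) are bought as such; diketo and triketo esters are drawn as keto forms although they are largely enolised.

**Step 1**
Reactants: 1 dehydroacetic acid (3-acetyl-4-hydroxy-6-methyl-2H-pyran-2-one)
Product: 3 methyl 3,5-dioxohexanoate, via methyl 2-acetyl-3,5-dioxohexanoate 2 (not isolated)
Conditions: Mg(OMe)2 (2.5 equiv), MeOH, reflux; then cold 2 M HCl
Reagents that add atoms: magnesium methoxide, C[O-].C[O-].[Mg+2] (its methoxide becomes the ester OMe)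
Why: Methoxide opens the pyranone lactone to the triacylmethane 2, which loses its acetyl group as methyl acetate by retro-Claisen cleavage, and the magnesium chelate protects the resulting diketo ester from further cleavage (lactone alcoholysis followed by retro-Claisen deacylation).

**Step 2**
Reactants: 3 methyl 3,5-dioxohexanoate; 4 methyl hexanoate
Product: 6 methyl 3,5,7-trioxododecanoate, via trilithium trianion of methyl 3,5-dioxohexanoate 5 (not isolated)
Conditions: LiN(iPr)2 (3.3 equiv), THF, −78 to 0 °C; then 4 (0.5 equiv), 0 °C; then cold 1 M HCl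
Reagents that add atoms: none
Why: Threefold deprotonation leaves the terminal C6 carbanion as the last-formed and most nucleophilic site, so Claisen-type acylation by the ester occurs there only; the excess of trianion absorbs the extra proton of the more acidic product (polyanion acylation).

**Step 3**
Reactants: 6 methyl 3,5,7-trioxododecanoate
Product: 8 methyl 2,4-dihydroxy-6-pentylbenzoate, via aldol adduct methyl 2-hydroxy-4,6-dioxo-2-pentylcyclohexane-1-carboxylate 7 (not isolated)
Conditions: Cs2CO3 (1.5 equiv), MeOH, 23 °C; then 3 M HCl, 23 °C
Reagents that add atoms: none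
Why: In the carbonate-generated enolate mixture of 6, the C2 carbanion, flanked by the ester and the C3 ketone, adds to the C7 ketone and forms the C2–C7 bond (ring bond C1–C6 of the benzoate) in the carbocycle 7; E1cB loss of one molecule of water and enolisation of the C3 and C5 carbonyls, completed by the acid quench, give the aromatic ring. The closest known reaction type is the base-mediated aldol cycloaromatisation of 3,5,7-triketo esters to 6-substituted 2,4-dihydroxybenzoates, the laboratory counterpart of tetraketide folding. The six-membered ring closes in a 6-(enolendo)-exo-trig aldol addition. No stereocentre remains, since the two sp3 centres of 7 are erased on aromatisation. The step needs the C2-to-C7 folding in preference to the C8-to-C3 aldol, the C6-to-C1 Claisen closure to an acylphloroglucinol and O-acylation to a 4-hydroxy-2-pyrone. This is secured because C2–H lies between two carbonyls and is far more acidic than the C8–H of the pentyl chain, the C7 ketone is a better electrophile than the methyl ester, and the protic medium without a chelating divalent metal keeps the ester from acting as an acyl donor, while methanol makes ester exchange degenerate.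

**Step 4**
Reactants: 8 methyl 2,4-dihydroxy-6-pentylbenzoate
Product: 9 methyl 4-(benzyloxy)-2-hydroxy-6-pentylbenzoate
Conditions: BnBr (1.05 equiv), K2CO3 (1.2 equiv), acetone, reflux
Reagents that add atoms: benzyl bromide, BrCc1ccccc1
Why: The 4-hydroxyl is the more acidic and unchelated one, whereas the 2-hydroxyl is hydrogen-bonded to the ester carbonyl, so the Williamson etherification should stop at the 4-O-benzyl ether.

**Step 5**
Reactants: 9 methyl 4-(benzyloxy)-2-hydroxy-6-pentylbenzoate
Product: 10 methyl 4-(benzyloxy)-2-methoxy-6-pentylbenzoate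
Conditions: MeI (3 equiv), K2CO3 (2 equiv), DMF, 40 °C
Reagents that add atoms: iodomethane, CI
Why: With only the chelated phenol left, excess iodomethane in a dipolar aprotic solvent breaks the hydrogen bond and methylates it (Williamson etherification).

**Step 6**
Reactants: 10 methyl 4-(benzyloxy)-2-methoxy-6-pentylbenzoate
Product: 11 4-(benzyloxy)-2-methoxy-6-pentylbenzoic acid
Conditions: KOH (5 equiv), DMSO–H2O 4:1, 90 °C; then cold 1 M HCl
Reagents that add atoms: potassium hydroxide, [K+].[OH-] (hydroxide oxygen ends in the carboxyl group)
Why: Poorly solvated hydroxide in hot aqueous DMSO saponifies the di-ortho-substituted benzoate while both ethers are inert, and cold acidification avoids decarboxylation of the electron-rich acid (ester saponification).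

**Step 7**
Reactants: 11 4-(benzyloxy)-2-methoxy-6-pentylbenzoic acid (the portion destined for ring B)
Product: 12 4-hydroxy-2-methoxy-6-pentylbenzoic acid
Conditions: H2 (1 atm), Pd/C (10 wt% Pd), EtOAc, 23 °C
Reagents that add atoms: none
Why: Catalytic hydrogenolysis cleaves the benzyl aryl ether under neutral conditions at room temperature, which spares the decarboxylation-prone acid.

**Step 8**
Reactants: 12 4-hydroxy-2-methoxy-6-pentylbenzoic acid
Product: 13 benzyl 4-hydroxy-2-methoxy-6-pentylbenzoate
Conditions: BnBr (1.0 equiv), KHCO3 (1.1 equiv), DMF, 23 °C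
Reagents that add atoms: benzyl bromide, BrCc1ccccc1
Why: Hydrogen carbonate deprotonates the carboxylic acid but not the phenol, and SN2 alkylation at the carboxylate oxygen is not slowed by the two ortho substituents (carboxylate O-alkylation).

**Step 9**
Reactants: 11 4-(benzyloxy)-2-methoxy-6-pentylbenzoic acid; 13 benzyl 4-hydroxy-2-methoxy-6-pentylbenzoate
Product: 15 benzyl 4-{[4-(benzyloxy)-2-methoxy-6-pentylbenzoyl]oxy}-2-methoxy-6-pentylbenzoate, via 4-(benzyloxy)-2-methoxy-6-pentylbenzoic trifluoroacetic anhydride 14 (not isolated)
Conditions: (CF3CO)2O (4 equiv), toluene, 23 °C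
Reagents that add atoms: none
Why: The electron-rich, di-ortho-substituted acid forms a mixed anhydride that ionises readily to a stabilised acylium ion, which is captured by the only free hydroxyl, the 4-OH of 13 (mixed-anhydride esterification by the trifluoroacetic anhydride method).

**Step 10**
Reactants: 15 benzyl 4-{[4-(benzyloxy)-2-methoxy-6-pentylbenzoyl]oxy}-2-methoxy-6-pentylbenzoate
Product: 16 4-O-demethylplanaic acid
Conditions: H2 (1 atm), Pd/C (10 wt% Pd), EtOAc, 23 °C
Reagents that add atoms: none
Why: Hydrogenolysis removes the benzyl ester and the benzyl ether in one neutral operation, under which the base-labile aryl ester link and the methyl ethers are untouched.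

**Compound list**
1 | dehydroacetic acid (3-acetyl-4-hydroxy-6-methyl-2H-pyran-2-one) | CC(=O)C1=C(O)C=C(C)OC1=O | starting material
2 | methyl 2-acetyl-3,5-dioxohexanoate (ring-opened triacylmethane, not isolated) | CC(=O)CC(=O)C(C(C)=O)C(=O)OC | intermediate
3 | methyl 3,5-dioxohexanoate | CC(=O)CC(=O)CC(=O)OC | intermediate
4 | methyl hexanoate | CCCCCC(=O)OC | starting material
5 | trilithium trianion of methyl 3,5-dioxohexanoate (not isolated) | [Li+].[Li+].[Li+].C=C([O-])C=C([O-])C=C([O-])OC | intermediate
6 | methyl 3,5,7-trioxododecanoate | CCCCCC(=O)CC(=O)CC(=O)CC(=O)OC | intermediate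
7 | methyl 2-hydroxy-4,6-dioxo-2-pentylcyclohexane-1-carboxylate (aldol adduct, mixture of diastereomers, not isolated) | CCCCCC1(O)CC(=O)CC(=O)C1C(=O)OC | intermediate
8 | methyl 2,4-dihydroxy-6-pentylbenzoate | CCCCCc1cc(O)cc(O)c1C(=O)OC | intermediate
9 | methyl 4-(benzyloxy)-2-hydroxy-6-pentylbenzoate | CCCCCc1cc(OCc2ccccc2)cc(O)c1C(=O)OC | intermediate
10 | methyl 4-(benzyloxy)-2-methoxy-6-pentylbenzoate | CCCCCc1cc(OCc2ccccc2)cc(OC)c1C(=O)OC | intermediate
11 | 4-(benzyloxy)-2-methoxy-6-pentylbenzoic acid (ring A acid) | CCCCCc1cc(OCc2ccccc2)cc(OC)c1C(=O)O | intermediate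
12 | 4-hydroxy-2-methoxy-6-pentylbenzoic acid | CCCCCc1cc(O)cc(OC)c1C(=O)O | intermediate
13 | benzyl 4-hydroxy-2-methoxy-6-pentylbenzoate (ring B phenol) | CCCCCc1cc(O)cc(OC)c1C(=O)OCc1ccccc1 | intermediate
14 | 4-(benzyloxy)-2-methoxy-6-pentylbenzoic trifluoroacetic anhydride (not isolated) | CCCCCc1cc(OCc2ccccc2)cc(OC)c1C(=O)OC(=O)C(F)(F)F | intermediate
15 | benzyl 4-{[4-(benzyloxy)-2-methoxy-6-pentylbenzoyl]oxy}-2-methoxy-6-pentylbenzoate | CCCCCc1cc(OC(=O)c2c(CCCCC)cc(OCc3ccccc3)cc2OC)cc(OC)c1C(=O)OCc1ccccc1 | intermediate
16 | 4-O-demethylplanaic acid | CCCCCc1cc(OC(=O)c2c(CCCCC)cc(O)cc2OC)cc(OC)c1C(=O)O | target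

**Count**
Total steps: 10. Longest linear sequence: 10 steps (1 → 3 → 6 → 8 → 9 → 10 → 11 → 12 → 13 → 15 → 16, with acid 11 entering a second time in step 9).

**Steps most likely to fail**

Step 2. The trianion may be quenched by proton transfer from the α-methylene of the enolisable ester and from the more acidic product, so that conversion stalls and self-condensation of the ester intervenes. The fallback sets out from 4 and makes the chain in the other order, so that the last carbon–carbon bond is formed with a non-enolisable electrophile. Pentane-2,4-dione is deprotonated twice (LiN(iPr)2, 2 equiv, THF, 0 °C) and acylated at its terminal carbon by 4 to give undecane-2,4,6-trione F1. Threefold deprotonation of F1 (LiN(iPr)2, 3 equiv, THF, 0 °C; the methyl terminus should ionise in preference to the C7 methylene) and carboxylation with CO2 at −78 °C should give 3,5,7-trioxododecanoic acid F2. Cold esterification with Me3SiCHN2 in toluene–MeOH returns to the route at 6.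

Step 3. The chain may fold the wrong way: Claisen closure of C6 onto the ester, lactonisation to a 4-hydroxy-2-pyrone, or retro-Claisen cleavage of the triketone under base. The fallback sets out from 4 and locks the carboxyl group in a dioxinone, so that it cannot act as an acyl donor while the same C2–C7 aldol bond is formed.
- Ester 4 is converted to N-methoxy-N-methylhexanamide F3 (MeNH(OMe)·HCl, iPrMgCl, THF, −20 °C).
- Commercial 2,2,6-trimethyl-4H-1,3-dioxin-4-one is acetylated at its methyl group (LiN(SiMe3)2, THF, −78 °C; then acetyl chloride) to 2,2-dimethyl-6-(2-oxopropyl)-4H-1,3-dioxin-4-one F4.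
- Double deprotonation of F4 (LiN(iPr)2, 2 equiv, THF, −78 °C) and acylation by F3 should give 6-(2,4-dioxononyl)-2,2-dimethyl-4H-1,3-dioxin-4-one F5.
- Et3N in CH2Cl2 at 23 °C should bring about aldol closure and dehydration to 7-hydroxy-2,2-dimethyl-5-pentyl-4H-1,3-benzodioxin-4-one F6.
- NaOMe in MeOH at 50 °C opens the dioxinone with loss of acetone and returns to the route at 8.

Step 9. Acyl transfer from the di-ortho-substituted acid may be slow, so that trifluoroacetylation of the phenol, ring C-acylation or acid-induced loss of the benzyl ether competes. The fallback sets out from 11 and replaces the acid-promoted acylium transfer by base-mediated acylation with an isolated acyl donor. Acid 11 is converted with oxalyl chloride and catalytic DMF in CH2Cl2 at 0 °C to 4-(benzyloxy)-2-methoxy-6-pentylbenzoyl chloride F7. F7 is added to phenol 13 with Et3N and catalytic 4-(dimethylamino)pyridine in CH2Cl2 at 23 °C, returning to the route at 15.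

**Further compounds**
F1 | step 2 | undecane-2,4,6-trione | CCCCCC(=O)CC(=O)CC(C)=O
F2 | step 2 | 3,5,7-trioxododecanoic acid | CCCCCC(=O)CC(=O)CC(=O)CC(=O)O
F3 | step 3 | N-methoxy-N-methylhexanamide | CCCCCC(=O)N(C)OC
F4 | step 3 | 2,2-dimethyl-6-(2-oxopropyl)-4H-1,3-dioxin-4-one | CC(=O)CC1=CC(=O)OC(C)(C)O1
F5 | step 3 | 6-(2,4-dioxononyl)-2,2-dimethyl-4H-1,3-dioxin-4-one | CCCCCC(=O)CC(=O)CC1=CC(=O)OC(C)(C)O1
F6 | step 3 | 7-hydroxy-2,2-dimethyl-5-pentyl-4H-1,3-benzodioxin-4-one | CCCCCc1cc(O)cc2OC(C)(C)OC(=O)c12
F7 | step 9 | 4-(benzyloxy)-2-methoxy-6-pentylbenzoyl chloride | CCCCCc1cc(OCc2ccccc2)cc(OC)c1C(Cl)=O
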